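## Retrosynthetic overview

1. Target 12 ⇒ hydroxy diacid lactone 8 + (R)-malic acid 9. The last step is a C1-selective acylation through the O-trifluoroacetyl malic anhydride, with no protecting groups.
2. 8 ⇒ bis-lactone 7 by hydrolysis. The 13-membered lactone hides both the ω-hydroxyl and the side-chain carboxyl.
3. 7 ⇒ cyclic ketene silyl acetal 3 + dimethyl 2-oxoglutarate 4. This is the C–C bond of the biosynthesis (acyl donor α-carbon to the keto carbon of 2-oxoglutarate), made as one catalytic anti-selective aldol that sets both stereocentres.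
4. Ring order: the only ring of the target, the γ-lactone, closes directly after the aldol by attack of the new tertiary hydroxyl on the γ-ester, as 2-alkylhomocitrates lactonise in nature. The macrolactone comes in with 1 and is opened in step 3.
5. 3 ⇒ oxacyclotridecan-2-one 1 (commercial, as are 4 and 9).

Assumption: the (S,S)-Bn-box complex of Sn(OTf)2 is taken to add the nucleophile to the si face of a chelated α-keto ester, as the Cu(OTf)2/tert-butyl-box catalyst does, so the (R,R)-ligand, 2,2'-(propane-2,2-diyl)bis[(4R)-4-benzyl-4,5-dihydro-1,3-oxazole], is specified for re-face attack; if the first run gives the mirror-image lactone, the (S,S)-ligand is used and nothing else changes.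

## Route

Step 1
Reactants: 1 oxacyclotridecan-2-one (12-dodecanolide)
Product: 3 (E)-2-(trimethylsilyloxy)oxacyclotridec-2-ene, via lithium enolate 2 (not isolated)
Conditions: LiN(iPr)2 (1.15 equiv, commercial solution), THF, −78 °C, 1 added over 30 min; Me3SiCl (1.3 equiv), −78 °C → rt; pentane, filter, concentrate, used crude
Reagents that add atoms: chlorotrimethylsilane, C[Si](C)(C)Cl
Why: Kinetic deprotonation of the s-trans ester through the Ireland chair transition state gives the enolate with O–Li trans to C4 (the ring-cis enolate that the 13-membered ring also favours), and O-silylation (silyl ketene acetal formation) fixes that single geometry; no stereocentre is formed.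

Step 2
Reactants: 3 (E)-2-(trimethylsilyloxy)oxacyclotridec-2-ene; 4 dimethyl 2-oxopentanedioate (dimethyl 2-oxoglutarate)
Product: 7 methyl (2R)-5-oxo-2-[(3S)-2-oxooxacyclotridecan-3-yl]oxolane-2-carboxylate, via silyl aldol adduct 5 (not isolated), via hydroxy diester 6 (not isolated)
Conditions: Sn(OTf)2 (10 mol %), (R,R)-Bn-box (11 mol %), CH2Cl2, −78 °C, 3 (1.3 equiv) added over 2 h; then 1 M HCl–THF, rt; then TsOH·H2O (10 mol %), PhMe, 70 °C
Reagents that add atoms: none
Why: Proposed new method: the divalent tin complex binds the 1,2-dicarbonyl unit of 4 as a five-membered chelate, the ketene acetal adds to the open re face of the ketone through an open Mukaiyama transition state that gives the anti adduct (carbinol oxygen and ring C4 on opposite sides of the ester C–carbinol C–C3–C2 zigzag), so the carbinol carbon becomes (R) and lactone C3 becomes (S) in one event, silyl transfer frees the catalyst, HCl removes the silyl ether and TsOH closes the five-membered lactone on the γ-ester with loss of methanol, which mirrors the C–C bond formation and lactonisation of the alkylhomocitrate pathway; the closest known reaction type is the anti-selective Mukaiyama aldol of thioester silyl ketene acetals with pyruvate esters under Sn(OTf)2–bis(oxazoline) catalysis, and new here are the lactone-derived ketene acetal as donor and the 2-oxoglutarate diester as acceptor.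

Step 3
Reactants: 7 methyl (2R)-5-oxo-2-[(3S)-2-oxooxacyclotridecan-3-yl]oxolane-2-carboxylate
Product: 8 (2R)-2-[(1S)-1-carboxy-11-hydroxyundecyl]-5-oxooxolane-2-carboxylic acid
Conditions: 3 M H2SO4 (aq)–1,4-dioxane (1:1), 95 °C, 24–48 h; EtOAc extraction, evaporate from toluene
Reagents that add atoms: water, O
Why: Acid-catalysed acyl–oxygen ester hydrolysis cleaves the methyl ester and opens the macrolactone (driven by the large excess of water), while the γ-lactone is the stable form of the 2-hydroxyglutarate unit in acid and persists or re-forms on concentration; no enolate is formed, so neither stereocentre can epimerise and retro-aldol or β-elimination are excluded.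

Step 4
Reactants: 8 (2R)-2-[(1S)-1-carboxy-11-hydroxyundecyl]-5-oxooxolane-2-carboxylic acid; 9 (R)-malic acid
Product: 12 (2R)-2-[(1S)-1-carboxy-11-{[(2R)-3-carboxy-2-hydroxypropanoyl]oxy}undecyl]-5-oxooxolane-2-carboxylic acid, via trifluoroacetylmalic anhydride 10 (not isolated), via trifluoroacetate ester 11 (not isolated)
Conditions: 9 (1.5 equiv), (CF3CO)2O (neat), 0 °C → rt, 2 h, evaporate to dryness in the same flask; then 8, THF, rt, 12 h; then H2O–THF, rt, 4 h; reverse-phase chromatography
Reagents that add atoms: none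
Why: The primary alcohol opens the unsymmetrical cyclic anhydride at the carbonyl next to the trifluoroacetoxy-bearing carbon, the more electrophilic one (regioselective anhydride alcoholysis, the established way to malic acid 1-monoesters), the hindered carboxylic acids of 8 only form reversible mixed anhydrides, water then hydrolyses the labile trifluoroacetate, and the (R) centre of malic acid is never touched.

## Compound list

1 | oxacyclotridecan-2-one | O=C1CCCCCCCCCCCO1 | starting material
2 | lithium oxacyclotridec-2-en-2-olate (O–Li trans to C4) | [Li+].[O-]/C1=C/CCCCCCCCCCO1 | intermediate (not isolated)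
3 | (E)-2-(trimethylsilyloxy)oxacyclotridec-2-ene | C[Si](C)(C)O/C1=C/CCCCCCCCCCO1 | intermediate
4 | dimethyl 2-oxopentanedioate | COC(=O)CCC(=O)C(=O)OC | starting material
5 | dimethyl (2R)-2-[(3S)-2-oxooxacyclotridecan-3-yl]-2-(trimethylsilyloxy)pentanedioate | O=C2OCCCCCCCCCC[C@H]2[C@@](O[Si](C)(C)C)(C(=O)OC)CCC(=O)OC | intermediate (not isolated)
6 | dimethyl (2R)-2-hydroxy-2-[(3S)-2-oxooxacyclotridecan-3-yl]pentanedioate | O=C2OCCCCCCCCCC[C@H]2[C@@](O)(C(=O)OC)CCC(=O)OC | intermediate (not isolated)
7 | methyl (2R)-5-oxo-2-[(3S)-2-oxooxacyclotridecan-3-yl]oxolane-2-carboxylate | O=C2OCCCCCCCCCC[C@H]2[C@@]1(C(=O)OC)CCC(=O)O1 | intermediate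
8 | (2R)-2-[(1S)-1-carboxy-11-hydroxyundecyl]-5-oxooxolane-2-carboxylic acid | OCCCCCCCCCC[C@H](C(=O)O)[C@@]1(C(=O)O)CCC(=O)O1 | intermediate
9 | (R)-malic acid | O=C(O)C[C@@H](O)C(=O)O | starting material
10 | (3R)-2,5-dioxooxolan-3-yl trifluoroacetate | O=C1C[C@@H](OC(=O)C(F)(F)F)C(=O)O1 | intermediate (not isolated)
11 | (2R)-2-[(1S)-1-carboxy-11-{[(2R)-3-carboxy-2-(trifluoroacetoxy)propanoyl]oxy}undecyl]-5-oxooxolane-2-carboxylic acid | O=C(O)C[C@@H](OC(=O)C(F)(F)F)C(=O)OCCCCCCCCCC[C@H](C(=O)O)[C@@]1(C(=O)O)CCC(=O)O1 | intermediate (not isolated)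
12 | (2R)-2-[(1S)-1-carboxy-11-{[(2R)-3-carboxy-2-hydroxypropanoyl]oxy}undecyl]-5-oxooxolane-2-carboxylic acid | O=C(O)C[C@@H](O)C(=O)OCCCCCCCCCC[C@H](C(=O)O)[C@@]1(C(=O)O)CCC(=O)O1 | target

## Step count and risks

Total steps: 4. Longest linear sequence: 4 (1 → 3 → 7 → 8 → 12).

**Step 2 (most likely to fail).** Neither an ester-derived ketene acetal nor a keto diester with a third carbonyl has been run with this catalyst class, so background addition, a competing chelate or low anti selectivity are all possible. The fallback sets out from 1 and returns at 8, and changes the donor to the acyclic thioester for which the anti-selective pyruvate aldol is known.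
- 1 is opened with Me2AlSEt (AlMe3 and ethanethiol, CH2Cl2, 0 °C → rt) to S-ethyl 12-hydroxydodecanethioate F1.
- LiN(iPr)2 (2.2 equiv) then Me3SiCl in THF at −78 °C silylates both the hydroxyl and the thioester enolate to give (Z)-1-(ethylsulfanyl)-1,12-bis(trimethylsilyloxy)dodec-1-ene F2.
- F2 and 4 under the step 2 catalyst, followed by the same HCl and TsOH treatment (at high dilution), give methyl (2R)-2-[(2S)-1-(ethylsulfanyl)-12-hydroxy-1-oxododecan-2-yl]-5-oxooxolane-2-carboxylate F3.
- LiOH–H2O2 in THF–H2O at 0 °C, Na2SO3, then HCl to pH 1 cleaves the thioester and the methyl ester and re-closes the γ-lactone to give 8.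

**Step 4.** The free acids of 8 may divert the anhydride, and some of the 4-ester regioisomer is expected. The fallback sets out from 8 and returns at 12, and replaces acylation of the alcohol by alkylation of a malate carboxylate.
- 8 with BnBr and KHCO3 in DMF gives benzyl (2R)-2-[(2S)-1-(benzyloxy)-12-hydroxy-1-oxododecan-2-yl]-5-oxooxolane-2-carboxylate F5.
- I2, PPh3 and imidazole convert it into benzyl (2R)-2-[(2S)-1-(benzyloxy)-12-iodo-1-oxododecan-2-yl]-5-oxooxolane-2-carboxylate F6.
- Commercial D-aspartic acid 4-benzyl ester is diazotised (NaNO2, aqueous H2SO4, 0 °C, retention) to (2R)-4-(benzyloxy)-2-hydroxy-4-oxobutanoic acid F7.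
- The caesium salt of F7 (Cs2CO3, DMF, rt) displaces the iodide of F6, so only the C1 carboxylate can form the ester, to give the tribenzyl ester of the target F8.
- H2 over Pd/C in EtOAc–MeOH removes the three benzyl groups to give 12.

**Step 3.** The macrolactone carbonyl sits next to a fully substituted carbon and may hydrolyse too slowly in acid. The fallback sets out from 7 and returns at 8, and replaces hydrolysis by transacylation to thioesters followed by peroxide cleavage.
- Excess Me2AlSEt (CH2Cl2, 0 °C → rt) converts all three acyl groups of 7 into S-ethyl thioesters to give S,S',S''-triethyl (3R,4S)-3,14-dihydroxytetradecane-1,3,4-tricarbothioate F4.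
- LiOH–H2O2 at 0 °C cleaves the thioesters within minutes, before retro-aldol can compete; Na2SO3 and acidification to pH 1 then close the γ-lactone to give 8.

## Further compounds

F1 | step 2 | S-ethyl 12-hydroxydodecanethioate | OCCCCCCCCCCCC(=O)SCC
F2 | step 2 | (Z)-1-(ethylsulfanyl)-1,12-bis(trimethylsilyloxy)dodec-1-ene | CCS/C(O[Si](C)(C)C)=C\CCCCCCCCCCO[Si](C)(C)C
F3 | step 2 | methyl (2R)-2-[(2S)-1-(ethylsulfanyl)-12-hydroxy-1-oxododecan-2-yl]-5-oxooxolane-2-carboxylate | OCCCCCCCCCC[C@H](C(=O)SCC)[C@@]1(C(=O)OC)CCC(=O)O1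
F4 | step 3 | S,S',S''-triethyl (3R,4S)-3,14-dihydroxytetradecane-1,3,4-tricarbothioate | OCCCCCCCCCC[C@H](C(=O)SCC)[C@@](O)(C(=O)SCC)CCC(=O)SCC
F5 | step 4 | benzyl (2R)-2-[(2S)-1-(benzyloxy)-12-hydroxy-1-oxododecan-2-yl]-5-oxooxolane-2-carboxylate | OCCCCCCCCCC[C@H](C(=O)OCc2ccccc2)[C@@]1(C(=O)OCc2ccccc2)CCC(=O)O1
F6 | step 4 | benzyl (2R)-2-[(2S)-1-(benzyloxy)-12-iodo-1-oxododecan-2-yl]-5-oxooxolane-2-carboxylate | ICCCCCCCCCC[C@H](C(=O)OCc2ccccc2)[C@@]1(C(=O)OCc2ccccc2)CCC(=O)O1
F7 | step 4 | (2R)-4-(benzyloxy)-2-hydroxy-4-oxobutanoic acid | O=C(OCc1ccccc1)C[C@@H](O)C(=O)O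
F8 | step 4 | 4-benzyl 1-{(11S)-12-(benzyloxy)-11-[(2R)-2-(benzyloxycarbonyl)-5-oxooxolan-2-yl]-12-oxododecyl} (2R)-2-hydroxybutanedioate | O=C(OCc3ccccc3)C[C@@H](O)C(=O)OCCCCCCCCCC[C@H](C(=O)OCc2ccccc2)[C@@]1(C(=O)OCc2ccccc2)CCC(=O)O1
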